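**Plan**
- Retrosynthesis cuts C9–C11 (chain C11–C16 taken off a C9 enol triflate), then C4–C18 (methyl taken off the C19 ester enolate), then C1–C10 and C4–C5 of ring A in one Diels–Alder step.
- Enabling feature: ring B carries methyl groups on C8 and C10 on either side of C9, which is the pattern of 2,6-dimethyl-1,4-benzoquinone with its carbonyls at C9 and C6; a dienyl silyl ether supplies C1–C4 and C19.
- Forward: ring B is bought as the quinone and ring A is closed onto it by a catalytic enantioselective [4+2]. Hydrogenation, C5 epimerisation and C6 deoxygenation give the trans-decalin 9-ketone, and C19 is oxidised and esterified. The C9 enol triflate is joined to the chain by a B-alkyl Suzuki–Miyaura coupling, then C4 is methylated, the silyl groups are removed and O15 is acetylated.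
- Stereochemistry: C10 from the chiral Lewis acid in the cycloaddition; C5 by base equilibration next to the C6 ketone; C4 by equatorial methylation anti to the axial C10 methyl; the 13E alkene from commercial (E)-3-methylpent-2-en-4-yn-1-ol.

Key step: step 3

Remark on numbering: labdane numbering is used for all bicyclic compounds (ring A = C1–C5 and C10; ring B = C5–C10; β is the face of the C10 methyl; C19 is the oxygenated carbon on C4).
Remark on the chemistry (assumption): the (R)-oxazaborolidinium is taken to expose the quinone face that leads to the 10S adduct; if the sense of induction is the opposite, the (S)-catalyst is used with nothing else changed.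

**Step 1**
Reactants: 1 (E)-penta-2,4-dienoic acid
Product: 2 (E)-penta-2,4-dien-1-ol
Conditions: LiAlH4, Et2O, 0 °C
Reagents that add atoms: none
Why: Hydride reduction of a carboxylic acid by LiAlH4 should give the primary alcohol by 1,2-delivery at 0 °C, leaving the conjugated diene and its E geometry untouched.

**Step 2**
Reactants: 2 (E)-penta-2,4-dien-1-ol
Product: 3 (E)-tert-butyldimethyl(penta-2,4-dien-1-yloxy)silane
Conditions: TBSCl, imidazole, CH2Cl2, 0 °C to rt
Reagents that add atoms: tert-butyldimethylsilyl chloride, CC(C)(C)[Si](C)(C)Cl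
Why: Imidazole-promoted silylation of a primary alcohol is routine, and the bulky silyl ether keeps the oxygen weakly Lewis basic for the next step.

**Step 3**
Reactants: 3 (E)-tert-butyldimethyl(penta-2,4-dien-1-yloxy)silane; 4 2,6-dimethyl-1,4-benzoquinone
Product: 5 cis-fused ene-dione adduct (4aR,5R,8aS)-5-[(tert-butyldimethylsilyloxy)methyl]-2,8a-dimethyl-4a,5,8,8a-tetrahydronaphthalene-1,4-dione
Conditions: (R)-3,3-diphenyl-1-(2-methylphenyl)tetrahydro-1H,3H-pyrrolo[1,2-c][1,3,2]oxazaborole (20 mol %) activated with HN(SO2CF3)2, CH2Cl2, −78 to −40 °C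
Reagents that add atoms: none
Why: The protonated oxazaborolidine binds the C6 carbonyl of 4 (the more basic and less hindered oxygen, flanked by two CH groups), so the carbon that becomes C10 is the electrophilic β-position and pairs with the unsubstituted diene terminus C1 in a concerted but asynchronous [4+2] cycloaddition, while the silyloxymethyl-bearing terminus C4 bonds to C5. The closest known reaction type is the oxazaborolidinium-catalysed enantioselective Diels–Alder reaction of unsymmetrical 1,4-benzoquinones with simple dienes. Ring A closes by suprafacial six-electron annulation of the four diene carbons across one quinone alkene, which forms C1–C10 and C4–C5 together and leaves the ring fusion cis. C10 takes its absolute configuration from the catalyst, whose aryl group shields one enantiotopic face of the bound quinone; C5 follows from suprafacial addition to the alkene (H cis to the C10 methyl), and C4 from the endo transition state together with the E diene geometry (CH2OTBS cis to C6). Regiochemistry is secured by Lewis acid coordination at the C6 carbonyl, site selectivity is not an issue because the two quinone alkenes are homotopic, and a second addition is held back by the hindered ene-dione of the product.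

**Step 4**
Reactants: 5 cis-fused ene-dione adduct
Product: 6 cis-fused saturated 6,9-dione (4α-CH2OTBS; 5β-H; 10β-methyl; C8 epimers)
Conditions: H2 (1 atm), Pd/C, EtOAc, rt
Reagents that add atoms: none
Why: Heterogeneous hydrogenation should saturate both the disubstituted C2=C3 alkene and the electron-poor C7=C8 alkene of the ene-dione without touching the ketones or the silyl ether; the C8 configuration formed is of no consequence because C8 is equilibrated in step 5 and becomes sp2 in step 10.

**Step 5**
Reactants: 6 cis-fused saturated 6,9-dione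
Product: 7 trans-fused 6,9-dione (4α-CH2OTBS equatorial; 5α-H; 8α-methyl equatorial; 10β-methyl)
Conditions: NaOMe (0.2 equiv), MeOH, 0 °C to rt
Reagents that add atoms: none
Why: Reversible enolisation toward C6 lets C5 settle in the trans-fused arrangement (thermodynamic epimerisation, favoured as in 5α-6-keto steroids and with the C4 substituent equatorial), while enolisation toward C9 places the C8 methyl equatorial and the quaternary C10 cannot change.

**Step 6**
Reactants: 7 trans-fused 6,9-dione
Product: 8 C6 mono-tosylhydrazone of 7 (C=N geometry not defined)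
Conditions: TsNHNH2 (1.05 equiv), MeOH, rt
Reagents that add atoms: 4-methylbenzenesulfonohydrazide, Cc1ccc(cc1)S(=O)(=O)NN
Why: Hydrazone condensation should occur only at C6 because the C9 carbonyl is screened by the quaternary C10 on one side and the methyl-bearing C8 on the other.

**Step 7**
Reactants: 8 C6 mono-tosylhydrazone
Product: 10 trans-decalin 9-ketone with C6 methylene (4α-CH2OTBS; 5α-H; 8α-methyl; 10β-methyl), via N-boryl tosylhydrazine 9 (not isolated)
Conditions: catecholborane, CHCl3, 0 °C; then NaOAc·3H2O, reflux
Reagents that add atoms: none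
Why: In this Caglioti-type reduction catecholborane adds H–B across the C=N bond and acetate then triggers loss of sulfinate and dinitrogen, leaving a methylene at C6 under conditions that spare the hindered C9 ketone, the silyl ether and the C5 configuration.

**Step 8**
Reactants: 10 trans-decalin 9-ketone
Product: 13 keto acid (4α-CO2H; 9-oxo), via primary alcohol 11 (not isolated), via aldehyde 12 (not isolated)
Conditions: CrO3, H2SO4, H2O, acetone, 0 °C to rt (Jones oxidation)
Reagents that add atoms: water, O
Why: The aqueous acid of the Jones oxidation cleaves the primary silyl ether and chromic acid then takes the alcohol through the aldehyde hydrate to the carboxylic acid, while the ketone is inert and the C4 configuration is irrelevant because it is reset in step 14.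

**Step 9**
Reactants: 13 keto acid
Product: 14 2-(trimethylsilyl)ethyl keto ester (4α-ester; 9-oxo)
Conditions: Me3SiCH2CH2OH, DCC, DMAP (cat.), CH2Cl2, 0 °C to rt
Reagents that add atoms: 2-(trimethylsilyl)ethanol, C[Si](C)(C)CCO
Why: Steglich esterification of the still unhindered secondary acid installs an ester that fluoride can later cleave at silicon, independent of the steric shielding the carboxyl will have once C4 is quaternary.

**Step 10**
Reactants: 14 2-(trimethylsilyl)ethyl keto ester
Product: 16 C9 enol triflate with C8=C9 alkene, via potassium enolate 15 (not isolated)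
Conditions: KN(SiMe3)2 (1.05 equiv), THF, −78 to −40 °C; then N-(5-chloropyridin-2-yl)bis(trifluoromethanesulfonyl)imide, −78 °C to rt
Reagents that add atoms: N-(5-chloropyridin-2-yl)-1,1,1-trifluoro-N-(trifluoromethylsulfonyl)methanesulfonamide, O=S(=O)(N(c1ccc(Cl)cn1)S(=O)(=O)C(F)(F)F)C(F)(F)F
Why: The ketone can enolise only toward C8 because C10 is quaternary and its α-hydrogen is several pKa units more acidic than the ester α-hydrogen, so one equivalent of base gives the ketone enolate, whose O-sulfonylation (enol triflate formation) fixes the C8=C9 alkene.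

**Step 11**
Reactants: 17 (E)-3-methylpent-2-en-4-yn-1-ol
Product: 18 (E)-tert-butyldimethyl[(3-methylpent-2-en-4-yn-1-yl)oxy]silane
Conditions: TBSCl, imidazole, CH2Cl2, 0 °C to rt
Reagents that add atoms: tert-butyldimethylsilyl chloride, CC(C)(C)[Si](C)(C)Cl
Why: Standard silylation of the primary allylic alcohol protects O15 for the organometallic steps and makes the small fragment less volatile.

**Step 12**
Reactants: 18 (E)-tert-butyldimethyl[(3-methylpent-2-en-4-yn-1-yl)oxy]silane
Product: 19 (E)-tert-butyldimethyl[(3-methylpenta-2,4-dien-1-yl)oxy]silane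
Conditions: H2 (1 atm), Pd/CaCO3 poisoned with Pb(OAc)2, quinoline, hexane, rt
Reagents that add atoms: none
Why: Semihydrogenation over the lead-poisoned catalyst (Lindlar reduction) should stop the terminal alkyne at the vinyl group and leave the E trisubstituted alkene, which becomes C13=C14, unchanged.

**Step 13**
Reactants: 16 C9 enol triflate; 19 (E)-tert-butyldimethyl[(3-methylpenta-2,4-dien-1-yl)oxy]silane
Product: 21 coupled diene ester 2-(trimethylsilyl)ethyl 15-(tert-butyldimethylsilyloxy)-18-norlabda-8,13E-dien-19-oate (ester 4α; H-4 β), via B-alkyl-9-BBN borane 20 (not isolated)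
Conditions: 9-BBN-H dimer, THF, 0 °C to rt; then 16, PdCl2(dppf) (dppf = 1,1'-bis(diphenylphosphino)ferrocene), AsPh3, K3PO4 (3 M aq), DMF, 50 °C
Reagents that add atoms: none
Why: 9-BBN-H should hydroborate only the terminal vinyl group of the diene, placing boron on C11, and the B-alkyl Suzuki–Miyaura coupling then joins C11 to C9 after oxidative addition of the enol triflate to zerovalent palladium, the bidentate phosphine limiting β-hydride elimination and the alkene positions and E geometry being retained.

**Step 14**
Reactants: 21 coupled diene ester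
Product: 23 2-(trimethylsilyl)ethyl 15-(tert-butyldimethylsilyloxy)labda-8,13E-dien-19-oate (4α-methyl; 4β-ester), via lithium ester enolate 22 (not isolated)
Conditions: LiN(i-Pr)2, THF, −78 to −20 °C; then DMPU, MeI, −78 to 0 °C
Reagents that add atoms: iodomethane, CI
Why: Ester enolate alkylation should occur from the α (equatorial) face because the β face of the exocyclic enolate is blocked by the 1,3-diaxial C10 methyl, which places the new methyl (C18) equatorial and the carboxylate (C19) axial and sets C4 as S.

**Step 15**
Reactants: 23 methylated bis-silyl compound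
Product: 24 15-hydroxylabda-8,13E-dien-19-oic acid
Conditions: Bu4NF (4 equiv), THF, rt to 40 °C; then aq NH4Cl
Reagents that add atoms: none
Why: Fluoride cleaves the Si–O bond of the allylic silyl ether and attacks the silicon of the 2-(trimethylsilyl)ethyl ester, whose fragmentation with loss of ethene frees the carboxylate without any attack at the hindered axial carbonyl (fluoride-mediated desilylation).

**Step 16**
Reactants: 24 15-hydroxylabda-8,13E-dien-19-oic acid
Product: 25 15-acetoxylabda-8,13E-dien-19-oic acid (target)
Conditions: Ac2O, pyridine, DMAP (cat.), CH2Cl2, 0 °C to rt; then H2O/pyridine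
Reagents that add atoms: acetic anhydride, CC(=O)OC(C)=O
Why: DMAP-catalysed acetylation takes the unhindered primary allylic alcohol, while the tertiary axial carboxylic acid is not lastingly acylated and is returned as the free acid by the aqueous pyridine work-up.

**Compound list**
1 | (E)-penta-2,4-dienoic acid | C=C/C=C/C(=O)O | starting material
2 | (E)-penta-2,4-dien-1-ol | C=C/C=C/CO | intermediate
3 | (E)-tert-butyldimethyl(penta-2,4-dien-1-yloxy)silane | C=C/C=C/CO[Si](C)(C)C(C)(C)C | intermediate
4 | 2,6-dimethyl-1,4-benzoquinone | CC1=CC(=O)C=C(C)C1=O | starting material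
5 | (4aR,5R,8aS)-5-[(tert-butyldimethylsilyloxy)methyl]-2,8a-dimethyl-4a,5,8,8a-tetrahydronaphthalene-1,4-dione; cis-fused adduct with 10β-methyl, 5β-H, 4α-CH2OTBS, alkenes C2=C3 and C7=C8, ketones at C6 and C9 | O=C1C(C)=CC(=O)[C@@H]2[C@H](CO[Si](C)(C)C(C)(C)C)C=CC[C@]12C | intermediate
6 | cis-fused saturated 6,9-dione (4α-CH2OTBS, 5β-H, 10β-methyl, both C8 epimers) | O=C1C(C)CC(=O)[C@@H]2[C@H](CO[Si](C)(C)C(C)(C)C)CCC[C@]12C | intermediate
7 | trans-fused 6,9-dione (4α-CH2OTBS, 5α-H, 8α-methyl, 10β-methyl) | O=C1[C@H](C)CC(=O)[C@H]2[C@H](CO[Si](C)(C)C(C)(C)C)CCC[C@]12C | intermediate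
8 | C6 mono-tosylhydrazone of 7 | O=C1[C@H](C)CC(=NNS(=O)(=O)c3ccc(C)cc3)[C@H]2[C@H](CO[Si](C)(C)C(C)(C)C)CCC[C@]12C | intermediate
9 | N-boryl tosylhydrazine (C6–N bearing the 1,3,2-benzodioxaborol-2-yl group, C6 configuration not defined) | O=C1[C@H](C)CC(N(B3Oc4ccccc4O3)NS(=O)(=O)c3ccc(C)cc3)[C@H]2[C@H](CO[Si](C)(C)C(C)(C)C)CCC[C@]12C | intermediate
10 | trans-decalin 9-ketone with C6 methylene (4α-CH2OTBS, 5α-H, 8α-methyl, 10β-methyl) | O=C1[C@H](C)CC[C@H]2[C@H](CO[Si](C)(C)C(C)(C)C)CCC[C@]12C | intermediate
11 | primary alcohol (4α-CH2OH, 9-oxo) | O=C1[C@H](C)CC[C@H]2[C@H](CO)CCC[C@]12C | intermediate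
12 | aldehyde (4α-CHO, 9-oxo) | O=C1[C@H](C)CC[C@H]2[C@H](C=O)CCC[C@]12C | intermediate
13 | keto acid (4α-CO2H, 5α-H, 8α-methyl, 10β-methyl, 9-oxo) | O=C1[C@H](C)CC[C@H]2[C@H](C(=O)O)CCC[C@]12C | intermediate
14 | 2-(trimethylsilyl)ethyl keto ester (4α-ester, 9-oxo) | O=C1[C@H](C)CC[C@H]2[C@H](C(=O)OCC[Si](C)(C)C)CCC[C@]12C | intermediate
15 | potassium enolate of 14 (C8=C9–OK) | [K+].[O-]C1=C(C)CC[C@H]2[C@H](C(=O)OCC[Si](C)(C)C)CCC[C@]12C | intermediate
16 | C9 enol triflate (C8=C9 alkene, 4α-ester, 5α-H, 10β-methyl) | O=S(=O)(OC1=C(C)CC[C@H]2[C@H](C(=O)OCC[Si](C)(C)C)CCC[C@]12C)C(F)(F)F | intermediate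
17 | (E)-3-methylpent-2-en-4-yn-1-ol | C#C/C(C)=C/CO | starting material
18 | (E)-tert-butyldimethyl[(3-methylpent-2-en-4-yn-1-yl)oxy]silane | C#C/C(C)=C/CO[Si](C)(C)C(C)(C)C | intermediate
19 | (E)-tert-butyldimethyl[(3-methylpenta-2,4-dien-1-yl)oxy]silane | C=C/C(C)=C/CO[Si](C)(C)C(C)(C)C | intermediate
20 | B-[(E)-5-(tert-butyldimethylsilyloxy)-3-methylpent-3-en-1-yl]-9-borabicyclo[3.3.1]nonane | CC(C)(C)[Si](C)(C)OC/C=C(\C)CCB1C2CCCC1CCC2 | intermediate
21 | 2-(trimethylsilyl)ethyl 15-(tert-butyldimethylsilyloxy)-18-norlabda-8,13E-dien-19-oate (ester 4α, H-4 β, 5α-H, 10β-methyl) | CC(C)(C)[Si](C)(C)OC/C=C(\C)CCC1=C(C)CC[C@H]2[C@H](C(=O)OCC[Si](C)(C)C)CCC[C@]12C | intermediate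
22 | lithium ester enolate of 21 (exocyclic C4=C19, enolate geometry not defined) | CC(C)(C)[Si](C)(C)OC/C=C(\C)CCC1=C(C)CC[C@H]2C(=C([O-])OCC[Si](C)(C)C)CCC[C@]12C.[Li+] | intermediate
23 | 2-(trimethylsilyl)ethyl 15-(tert-butyldimethylsilyloxy)labda-8,13E-dien-19-oate (4S,5R,10S) | CC(C)(C)[Si](C)(C)OC/C=C(\C)CCC1=C(C)CC[C@H]2[C@@](C)(C(=O)OCC[Si](C)(C)C)CCC[C@]12C | intermediate
24 | 15-hydroxylabda-8,13E-dien-19-oic acid (4S,5R,10S) | OC/C=C(\C)CCC1=C(C)CC[C@H]2[C@@](C)(C(=O)O)CCC[C@]12C | intermediate
25 | 15-acetoxylabda-8,13E-dien-19-oic acid (4S,5R,10S) | CC(=O)OC/C=C(\C)CCC1=C(C)CC[C@H]2[C@@](C)(C(=O)O)CCC[C@]12C | target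

**Totals**
Total step count: 16. Longest linear sequence: 14 steps (steps 1–10 and 13–16, from 1); the chain fragment takes 2 steps (11 and 12).

**Steps most likely to fail**

Step 3. The weakly nucleophilic diene may react too slowly at the methyl-bearing quinone carbon at the low temperature needed for face discrimination, or the silyl ether oxygen may compete for the boron centre, so that enantiofacial selectivity erodes. The fallback sets out from 3 and 4. They are combined with BF3·OEt2 in CH2Cl2 at −78 °C, which should give the racemic adduct F1 with the same regiochemistry and endo topology, since the achiral Lewis acid also sits on the C6 carbonyl. F1 is then resolved by preparative chromatography on a cellulose tris(3,5-dimethylphenylcarbamate) stationary phase. The (4aR,5R,8aS) enantiomer is 5, where the route is rejoined.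

Step 13. Oxidative addition and transmetalation at the tetrasubstituted triflate next to the quaternary C10 may be slow, so that protodeboronation of the alkylborane or β-hydride elimination overtakes the coupling. Hydroboration of the conjugated diene may also be incomplete. The fallback sets out from 16 and returns at 21:
- Stille coupling of 16 with tributyl(vinyl)stannane (Pd(PPh3)4, LiCl, THF, reflux) should give the 9-vinyl diene ester F2; this sp2–sp2 coupling tolerates the hindrance better.
- Hydroboration of the terminal vinyl group of F2 with 9-BBN-H should give the borane F3.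
- F3 is coupled (PdCl2(dppf), K3PO4, DMF/H2O) with the unhindered vinyl iodide (E)-tert-butyl[(3-iodobut-2-en-1-yl)oxy]dimethylsilane F5.
- F5 is made from but-2-yn-1-ol through its silyl ether (but-2-yn-1-yloxy)(tert-butyl)dimethylsilane F4 by hydrozirconation with Cp2Zr(H)Cl followed by I2.

The difficult C9–C11 bond is thus made as an sp2–sp2 bond and the sp3 coupling is moved to C12–C13.

Step 5. The cis and trans diones may equilibrate incompletely or to an unfavourable mixture, so that C5 is not set cleanly before the C6 carbonyl is removed. The fallback sets C5 kinetically; it sets out from 5 and returns at 10, replacing steps 4–7: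
- Luche reduction (NaBH4, CeCl3·7H2O, MeOH, −78 °C) at the less hindered C6 carbonyl should give the C6 allylic alcohol F6.
- Mesylation (MsCl, Et3N, CH2Cl2) gives the C6 mesylate F7, and elimination with DBU gives the trienone F8 (C2=C3, C5=C6, C7=C8, C9 ketone).
- Hydrogenation (H2, Pd/C, EtOAc) should deliver hydrogen to C5 from the α face opposite the C10 methyl while saturating the other alkenes, giving 10.

Any C4 epimer formed by alkene migration during the hydrogenation is harmless because C4 is planarised in step 14.

**Further compounds**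
F1 | step 3 | racemic adduct (5 together with its enantiomer) | O=C1C(C)=CC(=O)[C@@H]2[C@H](CO[Si](C)(C)C(C)(C)C)C=CC[C@]12C.O=C1C(C)=CC(=O)[C@H]2[C@@H](CO[Si](C)(C)C(C)(C)C)C=CC[C@@]12C
F2 | step 13 | 9-vinyl diene ester (2-(trimethylsilyl)ethyl ester 4α, C8=C9 and C11=C12 alkenes) | C=CC1=C(C)CC[C@H]2[C@H](C(=O)OCC[Si](C)(C)C)CCC[C@]12C
F3 | step 13 | B-alkyl-9-BBN borane from F2 (boron on C12) | B1(CCC3=C(C)CC[C@H]4[C@H](C(=O)OCC[Si](C)(C)C)CCC[C@]34C)C2CCCC1CCC2
F4 | step 13 | (but-2-yn-1-yloxy)(tert-butyl)dimethylsilane | CC#CCO[Si](C)(C)C(C)(C)C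
F5 | step 13 | (E)-tert-butyl[(3-iodobut-2-en-1-yl)oxy]dimethylsilane | C/C(I)=C\CO[Si](C)(C)C(C)(C)C
F6 | step 5 | C6 allylic alcohol from 5 (C6 configuration not defined) | O=C1C(C)=CC(O)[C@@H]2[C@H](CO[Si](C)(C)C(C)(C)C)C=CC[C@]12C
F7 | step 5 | C6 mesylate of F6 | O=C1C(C)=CC(OS(C)(=O)=O)[C@@H]2[C@H](CO[Si](C)(C)C(C)(C)C)C=CC[C@]12C
F8 | step 5 | trienone (C2=C3, C5=C6, C7=C8, 9-oxo, 4α-CH2OTBS, 10β-methyl) | O=C1C(C)=CC=C2[C@H](CO[Si](C)(C)C(C)(C)C)C=CC[C@]12C
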